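**Retrosynthetic overview**

1. The target is reached by desilylation and a redox adjustment at C3 of a ten-membered allylic alcohol. The cyclodecene is closed last, at C3–C4, by intramolecular Nozaki–Hiyama–Kishi addition of a (Z)-alkenyl iodide to an aldehyde.
2. The α-methylene-γ-butyrolactone is formed first, in the fragment union: a CrCl2-mediated intermolecular 2-(methoxycarbonyl)allylation of (Z)-3-iodobut-2-enal by a chiral allylic bromide makes C6–C7 and lactonises.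
3. The bromide comes from geraniol: Sharpless epoxidation and reductive opening set C10, ynone transfer hydrogenation sets C8, and hydroalumination–iodination plus carbonylation build the 2-(bromomethyl)enoate. The prenyl end is a masked C3 aldehyde.
4. The aldehyde (C4–C6, C15) comes from but-2-yn-1-ol by hydroalumination–iodination and oxidation.
5. Ring order: lactone (step 17), then cyclodecene (step 22).

Assumption: atom labels C1–C15 in the explanations and in the names of the macrocycles follow germacrane numbering (C1–C10 ring, C11–C13 lactone unit, C14 on C10, C15 on C4).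

**Route**

Step 1
Reactants: 1 geraniol, (2E)-3,7-dimethylocta-2,6-dien-1-ol
Product: 2 (2S,3S)-2,3-epoxygeraniol, [(2S,3S)-3-methyl-3-(4-methylpent-3-en-1-yl)oxiran-2-yl]methanol
Conditions: Ti(OiPr)4 (5 mol %), L-(+)-diethyl tartrate (7 mol %), t-BuOOH, 4 Å MS, CH2Cl2, −20 °C
Reagents that add atoms: tert-butyl hydroperoxide CC(C)(C)OO
Why: Katsuki–Sharpless asymmetric epoxidation, in which the titanium tartrate complex epoxidises only the allylic-alcohol alkene and the L-(+)-tartrate gives the (2S,3S)-epoxide (about 95 % ee), fixing the later C10 centre.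

Step 2
Reactants: 2 (2S,3S)-2,3-epoxygeraniol
Product: 3 (3S)-3,7-dimethyloct-6-ene-1,3-diol
Conditions: NaAlH2(OCH2CH2OMe)2, THF, 0 °C; aq. potassium sodium tartrate
Reagents that add atoms: none
Why: Hydroxyl-directed reductive epoxide opening, in which the alkoxyaluminate delivers hydride intramolecularly to C2 so that the C3–O bond and its configuration are kept and the 1,3-diol results.

Step 3
Reactants: 3 (3S)-3,7-dimethyloct-6-ene-1,3-diol
Product: 4 (3S)-3,7-dimethyl-1,3-bis(triethylsilyloxy)oct-6-ene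
Conditions: TESOTf (2.5 equiv), 2,6-lutidine, CH2Cl2, −78 to 0 °C
Reagents that add atoms: triethylsilyl trifluoromethanesulfonate CC[Si](CC)(CC)OS(=O)(=O)C(F)(F)F
Why: Silyl ether formation with the reactive silyl triflate, which protects the hindered tertiary alcohol as well as the primary one without touching the stereocentre.

Step 4
Reactants: 4 (3S)-3,7-dimethyl-1,3-bis(triethylsilyloxy)oct-6-ene
Product: 5 (3S)-3,7-dimethyl-3-(triethylsilyloxy)oct-6-en-1-ol
Conditions: PPTS (0.1 equiv), MeOH–CH2Cl2, 0 °C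
Reagents that add atoms: none
Why: Selective acid-catalysed solvolysis (deprotection), the unhindered primary TES ether being cleaved far faster than the tertiary one.

Step 5
Reactants: 5 (3S)-3,7-dimethyl-3-(triethylsilyloxy)oct-6-en-1-ol
Product: 6 (3S)-3,7-dimethyl-3-(triethylsilyloxy)oct-6-enal
Conditions: Dess–Martin periodinane, NaHCO3, CH2Cl2, rt
Reagents that add atoms: none
Why: Dess–Martin oxidation of the primary alcohol to the aldehyde under buffered conditions that leave the tertiary silyl ether and the alkene untouched.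

Step 6
Reactants: 7 prop-2-yn-1-ol
Product: 8 triethyl(prop-2-yn-1-yloxy)silane
Conditions: TESCl, imidazole, CH2Cl2, 0 °C
Reagents that add atoms: chlorotriethylsilane CC[Si](Cl)(CC)CC
Why: Standard silylation of a primary alcohol, giving an alkyne whose protecting group can later be removed under the mild conditions of step 4.

Step 7
Reactants: 8 triethyl(prop-2-yn-1-yloxy)silane; 6 (3S)-3,7-dimethyl-3-(triethylsilyloxy)oct-6-enal
Product: 10 (4RS,6S)-6,10-dimethyl-1,6-bis(triethylsilyloxy)undec-9-en-2-yn-4-ol, via lithium acetylide 9 (not isolated)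
Conditions: n-BuLi, THF, −78 °C; then 6, −78 to −30 °C; aq. NH4Cl
Reagents that add atoms: none
Why: Acetylide 1,2-addition to the aldehyde forms the C7–C8 bond, and the unselective new carbinol centre does not matter because it is oxidised in step 8.

Step 8
Reactants: 10 (4RS,6S)-6,10-dimethyl-1,6-bis(triethylsilyloxy)undec-9-en-2-yn-4-ol
Product: 11 (6S)-6,10-dimethyl-1,6-bis(triethylsilyloxy)undec-9-en-2-yn-4-one
Conditions: Dess–Martin periodinane, NaHCO3, CH2Cl2, 0 °C to rt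
Reagents that add atoms: none
Why: Dess–Martin oxidation of the propargylic alcohol gives the ynone for reagent-controlled reduction, with no base present that could eliminate the β-silyloxy group.

Step 9
Reactants: 11 (6S)-6,10-dimethyl-1,6-bis(triethylsilyloxy)undec-9-en-2-yn-4-one
Product: 12 (4R,6S)-6,10-dimethyl-1,6-bis(triethylsilyloxy)undec-9-en-2-yn-4-ol
Conditions: Ru[(R,R)-TsNCH(Ph)CH(Ph)NH](p-cymene) (1 mol %), i-PrOH, rt
Reagents that add atoms: none
Why: Noyori–Ikariya asymmetric transfer hydrogenation, in which the alkynyl group takes the place of the aryl group of an aryl ketone so that the (R,R)-catalyst gives the (4R)-propargylic alcohol (the C8 centre) under reagent control, independent of the remote C10 centre.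

Step 10
Reactants: 12 (4R,6S)-6,10-dimethyl-1,6-bis(triethylsilyloxy)undec-9-en-2-yn-4-ol
Product: 14 (2Z,4R,6S)-2-iodo-6,10-dimethyl-1,6-bis(triethylsilyloxy)undeca-2,9-dien-4-ol, via cyclic alkenylalanate 13 (not isolated)
Conditions: NaAlH2(OCH2CH2OMe)2, THF, 0 °C to rt; then I2, −78 °C
Reagents that add atoms: iodine [I][I]
Why: Hydroxyl-directed trans-hydroalumination of the propargylic alcohol puts aluminium on the distal alkyne carbon (C11) and hydrogen on C7, and iodinolysis with retention gives the (Z)-iodoalkene with iodine cis to C8.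

Step 11
Reactants: 14 (2Z,4R,6S)-2-iodo-6,10-dimethyl-1,6-bis(triethylsilyloxy)undeca-2,9-dien-4-ol
Product: 15 (2Z,4R,6S)-2-iodo-4-[(4-methoxybenzyl)oxy]-6,10-dimethyl-1,6-bis(triethylsilyloxy)undeca-2,9-diene
Conditions: NaH, 4-methoxybenzyl chloride, Bu4NI (cat.), THF–DMF, 0 °C to rt
Reagents that add atoms: 4-methoxybenzyl chloride COc1ccc(CCl)cc1
Why: Williamson etherification protects O8 as a PMB ether that survives palladium, CrCl2 and mild acid and is later removed oxidatively without touching the silyl ether.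

Step 12
Reactants: 15 (2Z,4R,6S)-2-iodo-4-[(4-methoxybenzyl)oxy]-6,10-dimethyl-1,6-bis(triethylsilyloxy)undeca-2,9-diene
Product: 16 methyl (2Z,4R,6S)-4-[(4-methoxybenzyl)oxy]-6,10-dimethyl-6-(triethylsilyloxy)-2-[(triethylsilyloxy)methyl]undeca-2,9-dienoate
Conditions: CO (1 atm), Pd(PPh3)4 (5 mol %), Et3N, MeOH–DMF, 50 °C
Reagents that add atoms: carbon monoxide [C-]#[O+]; methanol CO
Why: Palladium-catalysed alkoxycarbonylation (oxidative addition of zerovalent palladium to the C–I bond, CO insertion, methanolysis) keeps the alkene geometry and installs C12 on C11.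

Step 13
Reactants: 16 methyl (2Z,4R,6S)-4-[(4-methoxybenzyl)oxy]-6,10-dimethyl-6-(triethylsilyloxy)-2-[(triethylsilyloxy)methyl]undeca-2,9-dienoate
Product: 17 methyl (2Z,4R,6S)-2-(hydroxymethyl)-4-[(4-methoxybenzyl)oxy]-6,10-dimethyl-6-(triethylsilyloxy)undeca-2,9-dienoate
Conditions: PPTS (0.1 equiv), MeOH–CH2Cl2, 0 °C
Reagents that add atoms: none
Why: Selective solvolysis (deprotection) of the primary allylic TES ether, the tertiary TES ether and the PMB ether being stable under these conditions.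

Step 14
Reactants: 17 methyl (2Z,4R,6S)-2-(hydroxymethyl)-4-[(4-methoxybenzyl)oxy]-6,10-dimethyl-6-(triethylsilyloxy)undeca-2,9-dienoate
Product: 18 methyl (2E,4R,6S)-2-(bromomethyl)-4-[(4-methoxybenzyl)oxy]-6,10-dimethyl-6-(triethylsilyloxy)undeca-2,9-dienoate
Conditions: CBr4, PPh3, CH2Cl2, 0 °C
Reagents that add atoms: carbon tetrabromide BrC(Br)(Br)Br
Why: Appel reaction converts the primary allylic alcohol into the bromide under neutral conditions compatible with the PMB and TES ethers.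

Step 15
Reactants: 19 but-2-yn-1-ol
Product: 21 (2Z)-3-iodobut-2-en-1-ol, via cyclic alkenylalanate 20 (not isolated)
Conditions: NaAlH2(OCH2CH2OMe)2, THF, 0 °C to rt; then I2, −78 °C
Reagents that add atoms: iodine [I][I]
Why: Hydroxyl-directed trans-hydroalumination followed by iodinolysis gives only the (Z)-3-iodo isomer, which fixes the later C4=C5 geometry (C6 cis to the carbon that becomes C3).

Step 16
Reactants: 21 (2Z)-3-iodobut-2-en-1-ol
Product: 22 (2Z)-3-iodobut-2-enal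
Conditions: MnO2 (activated, excess), CH2Cl2, rt, dark; used at once
Reagents that add atoms: none
Why: Allylic oxidation with MnO2 is neutral and heterogeneous, so the sensitive (Z)-β-iodoenal forms without Z/E isomerisation.

Step 17
Reactants: 18 methyl (2E,4R,6S)-2-(bromomethyl)-4-[(4-methoxybenzyl)oxy]-6,10-dimethyl-6-(triethylsilyloxy)undeca-2,9-dienoate; 22 (2Z)-3-iodobut-2-enal
Product: 24 (4R,5S)-5-[(1Z)-2-iodoprop-1-en-1-yl]-4-{(1R,3S)-1-[(4-methoxybenzyl)oxy]-3,7-dimethyl-3-(triethylsilyloxy)oct-6-en-1-yl}-3-methylideneoxolan-2-one, via hydroxy ester 23 (not isolated)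
Conditions: CrCl2 (4 equiv, nickel-free), THF, 0 °C to rt; aq. NH4Cl; then PPTS (cat.), CH2Cl2, rt
Reagents that add atoms: none
Why: Nozaki–Hiyama-type (Barbier) 2-(alkoxycarbonyl)allylation, in which the allylchromium species (C8 trans to CH2Cr) adds through a chair transition state with the aldehyde substituent equatorial to give the 6,7-anti adduct and hence the trans-lactone, while allylic 1,3-strain with the cis ester holds H8 in the alkene plane so that the aldehyde bonds to C7 anti to the bulky C9 chain (OPMB outside), giving the 7,8-relationship of the target before the C6 oxygen closes the lactone.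

Step 18
Reactants: 24 (4R,5S)-5-[(1Z)-2-iodoprop-1-en-1-yl]-4-{(1R,3S)-1-[(4-methoxybenzyl)oxy]-3,7-dimethyl-3-(triethylsilyloxy)oct-6-en-1-yl}-3-methylideneoxolan-2-one
Product: 25 (4R,5S)-4-[(1R,3S)-1-hydroxy-3,7-dimethyl-3-(triethylsilyloxy)oct-6-en-1-yl]-5-[(1Z)-2-iodoprop-1-en-1-yl]-3-methylideneoxolan-2-one
Conditions: DDQ, CH2Cl2–pH 7 buffer, 0 °C
Reagents that add atoms: none
Why: Oxidative PMB ether cleavage by DDQ (hydride abstraction, then hydrolysis of the oxocarbenium ion) frees O8 without affecting the silyl ether, alkenyl iodide, lactone or alkenes.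

Step 19
Reactants: 25 (4R,5S)-4-[(1R,3S)-1-hydroxy-3,7-dimethyl-3-(triethylsilyloxy)oct-6-en-1-yl]-5-[(1Z)-2-iodoprop-1-en-1-yl]-3-methylideneoxolan-2-one
Product: 26 (1R,3S)-1-{(2S,3R)-2-[(1Z)-2-iodoprop-1-en-1-yl]-4-methylidene-5-oxooxolan-3-yl}-3,7-dimethyl-3-(triethylsilyloxy)oct-6-en-1-yl 2-methylpropanoate
Conditions: isobutyryl chloride, pyridine, DMAP (cat.), CH2Cl2, 0 °C to rt
Reagents that add atoms: 2-methylpropanoyl chloride CC(C)C(Cl)=O
Why: DMAP-catalysed acylation (esterification) of the only free hydroxyl installs the isobutyrate with retention at C8.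

Step 20
Reactants: 26 (1R,3S)-1-{(2S,3R)-2-[(1Z)-2-iodoprop-1-en-1-yl]-4-methylidene-5-oxooxolan-3-yl}-3,7-dimethyl-3-(triethylsilyloxy)oct-6-en-1-yl 2-methylpropanoate
Product: 27 (1R,3S)-5-(3,3-dimethyloxiran-2-yl)-1-{(2S,3R)-2-[(1Z)-2-iodoprop-1-en-1-yl]-4-methylidene-5-oxooxolan-3-yl}-3-methyl-3-(triethylsilyloxy)pentyl 2-methylpropanoate (both epoxide epimers)
Conditions: mCPBA (1.05 equiv), NaHCO3, CH2Cl2, 0 °C
Reagents that add atoms: 3-chloroperoxybenzoic acid OOC(=O)c1cccc(Cl)c1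
Why: Prilezhaev epoxidation is chemoselective for the electron-rich trisubstituted prenyl alkene over the electron-poor α-methylene lactone and the iodoalkene, and the new epoxide stereocentre is lost in step 21.

Step 21
Reactants: 27 (1R,3S)-5-(3,3-dimethyloxiran-2-yl)-1-{(2S,3R)-2-[(1Z)-2-iodoprop-1-en-1-yl]-4-methylidene-5-oxooxolan-3-yl}-3-methyl-3-(triethylsilyloxy)pentyl 2-methylpropanoate
Product: 28 (1R,3S)-1-{(2S,3R)-2-[(1Z)-2-iodoprop-1-en-1-yl]-4-methylidene-5-oxooxolan-3-yl}-3-methyl-6-oxo-3-(triethylsilyloxy)hexyl 2-methylpropanoate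
Conditions: H5IO6, THF–Et2O, 0 °C
Reagents that add atoms: none
Why: Periodic acid opens the trisubstituted epoxide and cleaves the resulting glycol (Malaprade-type oxidative cleavage) to unmask the C3 aldehyde with loss of acetone, while the C10 silyl ether prevents lactol formation.

Step 22
Reactants: 28 (1R,3S)-1-{(2S,3R)-2-[(1Z)-2-iodoprop-1-en-1-yl]-4-methylidene-5-oxooxolan-3-yl}-3-methyl-6-oxo-3-(triethylsilyloxy)hexyl 2-methylpropanoate
Product: 29 (3RS,4Z,6R,7R,8R,10S)-3-hydroxy-8-(2-methylpropanoyloxy)-10-(triethylsilyloxy)germacra-4,11(13)-dien-12,6-olide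
Conditions: CrCl2 (10 equiv), NiCl2 (0.1 equiv), DMSO–THF, rt, 2 mM, slow addition
Reagents that add atoms: none
Why: Nozaki–Hiyama–Kishi reaction, in which nickel-catalysed formation of the alkenylchromium species from the (Z)-iodide (retention of geometry) and its chemoselective 1,2-addition to the aldehyde at high dilution close the ten-membered ring, the C3 configuration being left to steps 23 and 24.

Step 23
Reactants: 29 (3RS,4Z,6R,7R,8R,10S)-3-hydroxy-8-(2-methylpropanoyloxy)-10-(triethylsilyloxy)germacra-4,11(13)-dien-12,6-olide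
Product: 30 (4Z,6R,7R,8R,10S)-8-(2-methylpropanoyloxy)-3-oxo-10-(triethylsilyloxy)germacra-4,11(13)-dien-12,6-olide
Conditions: Dess–Martin periodinane, NaHCO3, CH2Cl2, rt
Reagents that add atoms: none
Why: Dess–Martin oxidation converges both C3 epimers of the allylic alcohol into one (Z)-enone under neutral conditions that do not isomerise the alkene or the α-methylene lactone.

Step 24
Reactants: 30 (4Z,6R,7R,8R,10S)-8-(2-methylpropanoyloxy)-3-oxo-10-(triethylsilyloxy)germacra-4,11(13)-dien-12,6-olide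
Product: 31 (3S,4Z,6R,7R,8R,10S)-3-hydroxy-8-(2-methylpropanoyloxy)-10-(triethylsilyloxy)germacra-4,11(13)-dien-12,6-olide
Conditions: (R)-Me-CBS oxazaborolidine (1 equiv), catecholborane, CH2Cl2, −78 °C
Reagents that add atoms: none
Why: Corey–Bakshi–Shibata reduction, in which the (R)-oxazaborolidine treats the α-methyl alkenyl side as the large group and delivers hydride to the face that gives the (3S)-allylic alcohol under reagent control, with 1,2-selectivity and without reducing the esters or the exocyclic enoate at −78 °C.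

Step 25
Reactants: 31 (3S,4Z,6R,7R,8R,10S)-3-hydroxy-8-(2-methylpropanoyloxy)-10-(triethylsilyloxy)germacra-4,11(13)-dien-12,6-olide
Product: 32 (3S,4Z,6R,7R,8R,10S)-3,10-dihydroxy-8-(2-methylpropanoyloxy)germacra-4,11(13)-dien-12,6-olide (CNP0163972.1)
Conditions: HF·pyridine, pyridine, THF, 0 °C to rt
Reagents that add atoms: none
Why: Buffered fluoride desilylation removes the tertiary TES ether without ionising the allylic alcohol or opening the lactone, and no stereocentre is touched.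

**Compound list**

1 | geraniol, (2E)-3,7-dimethylocta-2,6-dien-1-ol | CC(C)=CCC/C(C)=C/CO | starting material
2 | (2S,3S)-2,3-epoxygeraniol | OC[C@@H]1O[C@@]1(C)CCC=C(C)C | intermediate
3 | (3S)-3,7-dimethyloct-6-ene-1,3-diol | OCC[C@@](C)(O)CCC=C(C)C | intermediate
4 | (3S)-3,7-dimethyl-1,3-bis(triethylsilyloxy)oct-6-ene | CC[Si](CC)(CC)OCC[C@@](C)(O[Si](CC)(CC)CC)CCC=C(C)C | intermediate
5 | (3S)-3,7-dimethyl-3-(triethylsilyloxy)oct-6-en-1-ol | OCC[C@@](C)(O[Si](CC)(CC)CC)CCC=C(C)C | intermediate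
6 | (3S)-3,7-dimethyl-3-(triethylsilyloxy)oct-6-enal | O=CC[C@@](C)(O[Si](CC)(CC)CC)CCC=C(C)C | intermediate
7 | prop-2-yn-1-ol | C#CCO | starting material
8 | triethyl(prop-2-yn-1-yloxy)silane | C#CCO[Si](CC)(CC)CC | intermediate
9 | lithium 3-(triethylsilyloxy)prop-1-yn-1-ide (not isolated) | [Li]C#CCO[Si](CC)(CC)CC | intermediate
10 | (4RS,6S)-6,10-dimethyl-1,6-bis(triethylsilyloxy)undec-9-en-2-yn-4-ol | CC[Si](CC)(CC)OCC#CC(O)C[C@@](C)(O[Si](CC)(CC)CC)CCC=C(C)C | intermediate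
11 | (6S)-6,10-dimethyl-1,6-bis(triethylsilyloxy)undec-9-en-2-yn-4-one | CC[Si](CC)(CC)OCC#CC(=O)C[C@@](C)(O[Si](CC)(CC)CC)CCC=C(C)C | intermediate
12 | (4R,6S)-6,10-dimethyl-1,6-bis(triethylsilyloxy)undec-9-en-2-yn-4-ol | CC[Si](CC)(CC)OCC#C[C@H](O)C[C@@](C)(O[Si](CC)(CC)CC)CCC=C(C)C | intermediate
13 | cyclic sodium alkenylalanate from 12 (Al on C2 and on the C4 oxygen, two 2-methoxyethoxy groups; not isolated) | CC[Si](CC)(CC)OCC1=C[C@@H](C[C@@](C)(O[Si](CC)(CC)CC)CCC=C(C)C)O[Al-]1(OCCOC)OCCOC.[Na+] | intermediate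
14 | (2Z,4R,6S)-2-iodo-6,10-dimethyl-1,6-bis(triethylsilyloxy)undeca-2,9-dien-4-ol | CC[Si](CC)(CC)OC/C(I)=C/[C@H](O)C[C@@](C)(O[Si](CC)(CC)CC)CCC=C(C)C | intermediate
15 | (2Z,4R,6S)-2-iodo-4-[(4-methoxybenzyl)oxy]-6,10-dimethyl-1,6-bis(triethylsilyloxy)undeca-2,9-diene | CC[Si](CC)(CC)OC/C(I)=C/[C@H](OCc1ccc(OC)cc1)C[C@@](C)(O[Si](CC)(CC)CC)CCC=C(C)C | intermediate
16 | methyl (2Z,4R,6S)-4-[(4-methoxybenzyl)oxy]-6,10-dimethyl-6-(triethylsilyloxy)-2-[(triethylsilyloxy)methyl]undeca-2,9-dienoate | CC[Si](CC)(CC)OC/C(C(=O)OC)=C/[C@H](OCc1ccc(OC)cc1)C[C@@](C)(O[Si](CC)(CC)CC)CCC=C(C)C | intermediate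
17 | methyl (2Z,4R,6S)-2-(hydroxymethyl)-4-[(4-methoxybenzyl)oxy]-6,10-dimethyl-6-(triethylsilyloxy)undeca-2,9-dienoate | OC/C(C(=O)OC)=C/[C@H](OCc1ccc(OC)cc1)C[C@@](C)(O[Si](CC)(CC)CC)CCC=C(C)C | intermediate
18 | methyl (2E,4R,6S)-2-(bromomethyl)-4-[(4-methoxybenzyl)oxy]-6,10-dimethyl-6-(triethylsilyloxy)undeca-2,9-dienoate | BrC/C(C(=O)OC)=C/[C@H](OCc1ccc(OC)cc1)C[C@@](C)(O[Si](CC)(CC)CC)CCC=C(C)C | intermediate
19 | but-2-yn-1-ol | CC#CCO | starting material
20 | cyclic sodium alkenylalanate from 19 (Al on C3 and on oxygen, two 2-methoxyethoxy groups; not isolated) | CC1=CCO[Al-]1(OCCOC)OCCOC.[Na+] | intermediate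
21 | (2Z)-3-iodobut-2-en-1-ol | C/C(I)=C/CO | intermediate
22 | (2Z)-3-iodobut-2-enal | C/C(I)=C/C=O | intermediate
23 | methyl (3S,4R,6S)-3-[(1S,2Z)-1-hydroxy-3-iodobut-2-en-1-yl]-4-[(4-methoxybenzyl)oxy]-6,10-dimethyl-2-methylidene-6-(triethylsilyloxy)undec-9-enoate (not isolated) | C=C(C(=O)OC)[C@@H]([C@H](O)/C=C(/C)I)[C@H](OCc1ccc(OC)cc1)C[C@@](C)(O[Si](CC)(CC)CC)CCC=C(C)C | intermediate
24 | (4R,5S)-5-[(1Z)-2-iodoprop-1-en-1-yl]-4-{(1R,3S)-1-[(4-methoxybenzyl)oxy]-3,7-dimethyl-3-(triethylsilyloxy)oct-6-en-1-yl}-3-methylideneoxolan-2-one | C=C1C(=O)O[C@H](/C=C(/C)I)[C@H]1[C@H](OCc1ccc(OC)cc1)C[C@@](C)(O[Si](CC)(CC)CC)CCC=C(C)C | intermediate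
25 | (4R,5S)-4-[(1R,3S)-1-hydroxy-3,7-dimethyl-3-(triethylsilyloxy)oct-6-en-1-yl]-5-[(1Z)-2-iodoprop-1-en-1-yl]-3-methylideneoxolan-2-one | C=C1C(=O)O[C@H](/C=C(/C)I)[C@H]1[C@H](O)C[C@@](C)(O[Si](CC)(CC)CC)CCC=C(C)C | intermediate
26 | (1R,3S)-1-{(2S,3R)-2-[(1Z)-2-iodoprop-1-en-1-yl]-4-methylidene-5-oxooxolan-3-yl}-3,7-dimethyl-3-(triethylsilyloxy)oct-6-en-1-yl 2-methylpropanoate | C=C1C(=O)O[C@H](/C=C(/C)I)[C@H]1[C@H](OC(=O)C(C)C)C[C@@](C)(O[Si](CC)(CC)CC)CCC=C(C)C | intermediate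
27 | (1R,3S)-5-(3,3-dimethyloxiran-2-yl)-1-{(2S,3R)-2-[(1Z)-2-iodoprop-1-en-1-yl]-4-methylidene-5-oxooxolan-3-yl}-3-methyl-3-(triethylsilyloxy)pentyl 2-methylpropanoate (both epoxide epimers) | C=C1C(=O)O[C@H](/C=C(/C)I)[C@H]1[C@H](OC(=O)C(C)C)C[C@@](C)(O[Si](CC)(CC)CC)CCC1OC1(C)C | intermediate
28 | (1R,3S)-1-{(2S,3R)-2-[(1Z)-2-iodoprop-1-en-1-yl]-4-methylidene-5-oxooxolan-3-yl}-3-methyl-6-oxo-3-(triethylsilyloxy)hexyl 2-methylpropanoate | C=C1C(=O)O[C@H](/C=C(/C)I)[C@H]1[C@H](OC(=O)C(C)C)C[C@@](C)(O[Si](CC)(CC)CC)CCC=O | intermediate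
29 | (3RS,4Z,6R,7R,8R,10S)-3-hydroxy-8-(2-methylpropanoyloxy)-10-(triethylsilyloxy)germacra-4,11(13)-dien-12,6-olide | C=C1C(=O)O[C@@H]2/C=C(/C)C(O)CC[C@](C)(O[Si](CC)(CC)CC)C[C@@H](OC(=O)C(C)C)[C@@H]12 | intermediate
30 | (4Z,6R,7R,8R,10S)-8-(2-methylpropanoyloxy)-3-oxo-10-(triethylsilyloxy)germacra-4,11(13)-dien-12,6-olide | C=C1C(=O)O[C@@H]2/C=C(/C)C(=O)CC[C@](C)(O[Si](CC)(CC)CC)C[C@@H](OC(=O)C(C)C)[C@@H]12 | intermediate
31 | (3S,4Z,6R,7R,8R,10S)-3-hydroxy-8-(2-methylpropanoyloxy)-10-(triethylsilyloxy)germacra-4,11(13)-dien-12,6-olide | C=C1C(=O)O[C@@H]2/C=C(/C)[C@@H](O)CC[C@](C)(O[Si](CC)(CC)CC)C[C@@H](OC(=O)C(C)C)[C@@H]12 | intermediate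
32 | (3S,4Z,6R,7R,8R,10S)-3,10-dihydroxy-8-(2-methylpropanoyloxy)germacra-4,11(13)-dien-12,6-olide, i.e. (3aR,4R,6S,9S,10Z,11aR)-6,9-dihydroxy-6,10-dimethyl-3-methylidene-2-oxo-2,3,3a,4,5,6,7,8,9,11a-decahydrocyclodeca[b]furan-4-yl 2-methylpropanoate | C=C1C(=O)O[C@@H]2/C=C(/C)[C@@H](O)CC[C@](C)(O)C[C@@H](OC(=O)C(C)C)[C@@H]12 | target

**Step count**

Total: 25 steps. Longest linear sequence: 22 steps (geraniol 1 to 32 through steps 1–5, 7–14 and 17–25).

**Steps most likely to fail**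

Step 17 (chromium allylation). The 6,7-trans-lactone outcome is well founded, but which face of the allyl unit bonds (C7 relative to C8) rests on a conformational argument and could be reversed or weak. The fallback sets out from ynone 11 and comes back at isobutyrate 26. Ynone 11 is reduced with the enantiomeric catalyst Ru[(S,S)-TsNCH(Ph)CH(Ph)NH](p-cymene) to the (4S)-propargylic alcohol F1. This is carried through the operations of steps 10 to 14: NaAlH2(OCH2CH2OMe)2 then I2 gives the (4S)-iodo alcohol F2, NaH and 4-methoxybenzyl chloride give the (4S)-PMB ether F3, CO/MeOH/Pd(PPh3)4 gives the (4S)-ester F4, PPTS/MeOH gives the (4S)-allylic alcohol F5, and CBr4/PPh3 gives the (4S)-bromide F6. CrCl2 coupling of F6 with 22, now bonding anti to the alkoxy group, gives the 8-epi lactone F7 with C6 and C7 correct. DDQ then gives the 8-epi alcohol F8, and a Mitsunobu esterification with isobutyric acid (PPh3, DIAD, toluene) inverts C8 while installing the ester, giving 26.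

Step 22 (ten-membered ring closure). Medium-ring Nozaki–Hiyama–Kishi closures can stall through oligomerisation or reduction of the iodide. The fallback closes the ring at C4=C5 by metathesis instead; it sets out from bromide 18 and comes back at 29. Bromide 18 is coupled with acrolein under the conditions of step 17 to give the 5-vinyl lactone F9. DDQ gives the alcohol F10, isobutyryl chloride/pyridine gives the isobutyrate F11, mCPBA gives the epoxide F12, and H5IO6 gives the aldehyde F13. CrCl2/NiCl2-mediated addition of 2-bromopropene to F13 gives the isopropenyl carbinol F14 as a C3-epimer mixture. Ring-closing metathesis of F14 with the second-generation Hoveyda–Grubbs catalyst RuCl2(H2IMes)(=CH-C6H4-2-OiPr) in dilute toluene at 80 °C expels ethene and gives 29, the ring size enforcing the Z alkene.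

Step 24 (C3 configuration). Reagent control can be overridden by the conformation of the macrocyclic enone. The fallback uses separation and inversion instead of reduction; it sets out from 29 and comes back at 31. Chromatography of 29 gives 31 directly together with the (3R)-alcohol F15. Mitsunobu reaction of F15 with formic acid (PPh3, DIAD, THF, 0 °C) gives the inverted (3S)-formate F16. Methanolysis of F16 with KHCO3 in MeOH at 0 °C gives 31.

**Further compounds**

F1 | step 17 | (4S,6S)-6,10-dimethyl-1,6-bis(triethylsilyloxy)undec-9-en-2-yn-4-ol | CC[Si](CC)(CC)OCC#C[C@@H](O)C[C@@](C)(O[Si](CC)(CC)CC)CCC=C(C)C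
F2 | step 17 | (2Z,4S,6S)-2-iodo-6,10-dimethyl-1,6-bis(triethylsilyloxy)undeca-2,9-dien-4-ol | CC[Si](CC)(CC)OC/C(I)=C/[C@@H](O)C[C@@](C)(O[Si](CC)(CC)CC)CCC=C(C)C
F3 | step 17 | (2Z,4S,6S)-2-iodo-4-[(4-methoxybenzyl)oxy]-6,10-dimethyl-1,6-bis(triethylsilyloxy)undeca-2,9-diene | CC[Si](CC)(CC)OC/C(I)=C/[C@@H](OCc1ccc(OC)cc1)C[C@@](C)(O[Si](CC)(CC)CC)CCC=C(C)C
F4 | step 17 | methyl (2Z,4S,6S)-4-[(4-methoxybenzyl)oxy]-6,10-dimethyl-6-(triethylsilyloxy)-2-[(triethylsilyloxy)methyl]undeca-2,9-dienoate | CC[Si](CC)(CC)OC/C(C(=O)OC)=C/[C@@H](OCc1ccc(OC)cc1)C[C@@](C)(O[Si](CC)(CC)CC)CCC=C(C)C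
F5 | step 17 | methyl (2Z,4S,6S)-2-(hydroxymethyl)-4-[(4-methoxybenzyl)oxy]-6,10-dimethyl-6-(triethylsilyloxy)undeca-2,9-dienoate | OC/C(C(=O)OC)=C/[C@@H](OCc1ccc(OC)cc1)C[C@@](C)(O[Si](CC)(CC)CC)CCC=C(C)C
F6 | step 17 | methyl (2E,4S,6S)-2-(bromomethyl)-4-[(4-methoxybenzyl)oxy]-6,10-dimethyl-6-(triethylsilyloxy)undeca-2,9-dienoate | BrC/C(C(=O)OC)=C/[C@@H](OCc1ccc(OC)cc1)C[C@@](C)(O[Si](CC)(CC)CC)CCC=C(C)C
F7 | step 17 | (4R,5S)-5-[(1Z)-2-iodoprop-1-en-1-yl]-4-{(1S,3S)-1-[(4-methoxybenzyl)oxy]-3,7-dimethyl-3-(triethylsilyloxy)oct-6-en-1-yl}-3-methylideneoxolan-2-one | C=C1C(=O)O[C@H](/C=C(/C)I)[C@H]1[C@@H](OCc1ccc(OC)cc1)C[C@@](C)(O[Si](CC)(CC)CC)CCC=C(C)C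
F8 | step 17 | (4R,5S)-4-[(1S,3S)-1-hydroxy-3,7-dimethyl-3-(triethylsilyloxy)oct-6-en-1-yl]-5-[(1Z)-2-iodoprop-1-en-1-yl]-3-methylideneoxolan-2-one | C=C1C(=O)O[C@H](/C=C(/C)I)[C@H]1[C@@H](O)C[C@@](C)(O[Si](CC)(CC)CC)CCC=C(C)C
F9 | step 22 | (4R,5R)-5-ethenyl-4-{(1R,3S)-1-[(4-methoxybenzyl)oxy]-3,7-dimethyl-3-(triethylsilyloxy)oct-6-en-1-yl}-3-methylideneoxolan-2-one | C=C1C(=O)O[C@H](C=C)[C@H]1[C@H](OCc1ccc(OC)cc1)C[C@@](C)(O[Si](CC)(CC)CC)CCC=C(C)C
F10 | step 22 | (4R,5R)-5-ethenyl-4-[(1R,3S)-1-hydroxy-3,7-dimethyl-3-(triethylsilyloxy)oct-6-en-1-yl]-3-methylideneoxolan-2-one | C=C1C(=O)O[C@H](C=C)[C@H]1[C@H](O)C[C@@](C)(O[Si](CC)(CC)CC)CCC=C(C)C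
F11 | step 22 | (1R,3S)-1-[(2R,3R)-2-ethenyl-4-methylidene-5-oxooxolan-3-yl]-3,7-dimethyl-3-(triethylsilyloxy)oct-6-en-1-yl 2-methylpropanoate | C=C1C(=O)O[C@H](C=C)[C@H]1[C@H](OC(=O)C(C)C)C[C@@](C)(O[Si](CC)(CC)CC)CCC=C(C)C
F12 | step 22 | (1R,3S)-5-(3,3-dimethyloxiran-2-yl)-1-[(2R,3R)-2-ethenyl-4-methylidene-5-oxooxolan-3-yl]-3-methyl-3-(triethylsilyloxy)pentyl 2-methylpropanoate | C=C1C(=O)O[C@H](C=C)[C@H]1[C@H](OC(=O)C(C)C)C[C@@](C)(O[Si](CC)(CC)CC)CCC1OC1(C)C
F13 | step 22 | (1R,3S)-1-[(2R,3R)-2-ethenyl-4-methylidene-5-oxooxolan-3-yl]-3-methyl-6-oxo-3-(triethylsilyloxy)hexyl 2-methylpropanoate | C=C1C(=O)O[C@H](C=C)[C@H]1[C@H](OC(=O)C(C)C)C[C@@](C)(O[Si](CC)(CC)CC)CCC=O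
F14 | step 22 | (1R,3S,6RS)-1-[(2R,3R)-2-ethenyl-4-methylidene-5-oxooxolan-3-yl]-6-hydroxy-3,7-dimethyl-3-(triethylsilyloxy)oct-7-en-1-yl 2-methylpropanoate | C=C1C(=O)O[C@H](C=C)[C@H]1[C@H](OC(=O)C(C)C)C[C@@](C)(O[Si](CC)(CC)CC)CCC(O)C(C)=C
F15 | step 24 | (3R,4Z,6R,7R,8R,10S)-3-hydroxy-8-(2-methylpropanoyloxy)-10-(triethylsilyloxy)germacra-4,11(13)-dien-12,6-olide | C=C1C(=O)O[C@@H]2/C=C(/C)[C@H](O)CC[C@](C)(O[Si](CC)(CC)CC)C[C@@H](OC(=O)C(C)C)[C@@H]12
F16 | step 24 | (3S,4Z,6R,7R,8R,10S)-3-(formyloxy)-8-(2-methylpropanoyloxy)-10-(triethylsilyloxy)germacra-4,11(13)-dien-12,6-olide | C=C1C(=O)O[C@@H]2/C=C(/C)[C@@H](OC=O)CC[C@](C)(O[Si](CC)(CC)CC)C[C@@H](OC(=O)C(C)C)[C@@H]12
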